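**Plan**

- Retrosynthetic cuts, in order: the O10 acetyl and O8 methacryloyl esters; the C10–O bond (hydration of an α-methylene ketone) and the C4–C5 oxirane; C8–C9 of the ten-membered ring; then C13–O, C11–C12/O6–C12 (one CO), C6–C7 and C1–C10 of the open chain.
- Enabling feature: in the ten-membered carbocycle, C9 is the only methylene lying between the C8 carbinol carbon (bonded to C7 of the butenolide ring) and the fully substituted C10 beside the C1 ketone. C8 can therefore be an aldehyde on the butenolide, C9–C10–C14 a 2-acylallyl metal, and C10(CH3)(OAc) the acetylated hydrate of the resulting enone.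
- Forward order: geranyl acetate supplies C1–C6 with the E alkene. C10/C9/C14 are added at C1, and C7/C8/C11/C13 at C6. The butenolide ring closes first (CO insertion), the ten-membered ring second (C8–C9), the oxirane third. C10–OH and the two esters come last.
- Stereochemistry: C6 comes from a chiral phosphoric acid catalyst. C8 comes from C6 in the macrocyclic transition state. C4/C5 and C10 come from peripheral attack on the ten-membered ring. The trans epoxide geometry comes from the E alkene of geranyl acetate.

Key step: step 15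

Remark on the chemistry: germacranolide numbering is used (C1 ketone, C4/C5 epoxide, C6 lactone carbinol, C7=C11 butenolide alkene, C8 ester carbinol, C10 tertiary acetate, C12 lactone carbonyl, C13 acetoxymethyl carbon, C14/C15 methyls). TBS = tert-butyldimethylsilyl, PMB = 4-methoxybenzyl. The C1 carbinol carbon created by the vinyllithium addition is carried as a mixture of both configurations until the double oxidation makes it a ketone, so the SMILES leave it undefined.

**Step 1**
Reactants: 1 geranyl acetate
Product: 3 (2E)-3-methyl-6-oxohex-2-en-1-yl acetate, via secondary ozonide 2 (not isolated)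
Conditions: O3 (1 equiv), CH2Cl2, −78 °C; then Me2S, −78 °C to rt
Reagents that add atoms: ozone, [O-][O+]=O
Why: Ozonolysis with reductive work-up; the electron-rich terminal trisubstituted alkene should react well before the C4=C5 alkene, which the allylic acetate deactivates, so the E geometry is carried over untouched.

**Step 2**
Reactants: 4 2,3-dibromopropene; 5 4-methoxybenzyl alcohol
Product: 7 1-{[(2-bromoprop-2-en-1-yl)oxy]methyl}-4-methoxybenzene, via sodium alkoxide 6 (not isolated)
Conditions: NaH, THF, 0 °C; then 4, Bu4NI (cat.), 0 °C to rt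
Reagents that add atoms: none
Why: Williamson ether synthesis; the alkoxide displaces the allylic bromide by SN2 while the vinylic bromide stays inert.

**Step 3**
Reactants: 7 2-bromoallyl PMB ether; 3 (2E)-3-methyl-6-oxohex-2-en-1-yl acetate
Product: 9 (2E)-6-hydroxy-7-{[(4-methoxybenzyl)oxy]methyl}-3-methylocta-2,7-dien-1-yl acetate, via vinyllithium 8 (not isolated)
Conditions: t-BuLi (2.0 equiv), Et2O, −78 °C; then 3, −78 °C; H2O
Reagents that add atoms: none
Why: Bromine–lithium exchange followed by 1,2-addition of the alkenyllithium forms C1–C10; at −78 °C the aldehyde outruns the acetate and β-elimination of the PMB oxide is slow, and the new C1 carbinol is racemic, which does not matter because C1 becomes a ketone in step 14.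

**Step 4**
Reactants: 9 C1 allylic alcohol
Product: 10 (2E)-6-[(tert-butyldimethylsilyl)oxy]-7-{[(4-methoxybenzyl)oxy]methyl}-3-methylocta-2,7-dien-1-yl acetate
Conditions: TBSCl, imidazole, DMF, rt
Reagents that add atoms: tert-butyldimethylsilyl chloride, CC(C)(C)[Si](C)(C)Cl
Why: Standard imidazole-promoted silylation of a secondary alcohol, which masks C1–OH under conditions that leave the acetate and PMB ether alone.

**Step 5**
Reactants: 10 silyl ether acetate
Product: 11 (2E)-6-[(tert-butyldimethylsilyl)oxy]-7-{[(4-methoxybenzyl)oxy]methyl}-3-methylocta-2,7-dien-1-ol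
Conditions: K2CO3 (cat.), MeOH, 0 °C to rt
Reagents that add atoms: none
Why: Base-catalysed transesterification (Zemplén-type methanolysis) removes the primary allylic acetate without touching the silyl or PMB ethers.

**Step 6**
Reactants: 11 C6 allylic alcohol
Product: 12 (2E)-6-[(tert-butyldimethylsilyl)oxy]-7-{[(4-methoxybenzyl)oxy]methyl}-3-methylocta-2,7-dienal
Conditions: DMP, CH2Cl2, 0 °C to rt
Reagents that add atoms: none
Why: Dess–Martin oxidation of a primary allylic alcohol stops at the enal and, being base-free, should not isomerise the E alkene.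

**Step 7**
Reactants: 13 tert-butyldimethyl(prop-2-yn-1-yloxy)silane; 14 2-(iodomethyl)-4,4,5,5-tetramethyl-1,3,2-dioxaborolane
Product: 17 tert-butyldimethyl{[4-(4,4,5,5-tetramethyl-1,3,2-dioxaborolan-2-yl)but-2-yn-1-yl]oxy}silane, via lithium acetylide 15 (not isolated), via boronate complex 16 (not isolated)
Conditions: n-BuLi, THF, −78 °C; then 14, −78 °C to rt
Reagents that add atoms: none
Why: Matteson-type homologation; the acetylide adds to boron and the alkynyl group of the ate complex migrates to carbon with loss of iodide, a standard entry to γ-substituted propargylboronates (C8–C7≡C11–C13).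

**Step 8**
Reactants: 12 enal; 17 propargylboronate
Product: 19 (4R,5E)-9-[(tert-butyldimethylsilyl)oxy]-3-{[(tert-butyldimethylsilyl)oxy]methyl}-10-{[(4-methoxybenzyl)oxy]methyl}-6-methylundeca-1,2,5,10-tetraen-4-ol, via allenyl borate 18 (not isolated)
Conditions: (S)-TRIP [(S)-3,3'-bis(2,4,6-triisopropylphenyl)-1,1'-binaphthyl-2,2'-diyl hydrogen phosphate] (10 mol %), 4 Å MS, toluene, 0 °C; aqueous work-up
Reagents that add atoms: none
Why: Chiral phosphoric acid-catalysed allenylboration; the propargylboronate reacts by SE2' through a closed six-membered transition state so that C7 bonds to C6 and a 2,3-allenol results, and the (S)-catalyst, chosen by analogy with the Re-face preference of its (R)-antipode in allyl- and propargylborations, should direct attack to the Si face of the enal and set C6 as R.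

**Step 9**
Reactants: 19 (R)-allenol
Product: 20 (5R)-4-{[(tert-butyldimethylsilyl)oxy]methyl}-3-(chloromethyl)-5-[(1E)-5-[(tert-butyldimethylsilyl)oxy]-6-{[(4-methoxybenzyl)oxy]methyl}-2-methylhepta-1,6-dien-1-yl]furan-2(5H)-one
Conditions: PdCl2 (5 mol %), CuCl2 (3 equiv), propylene oxide (HCl scavenger), CO (1 atm), THF, rt
Reagents that add atoms: carbon monoxide, [C-]#[O+]; CuCl2 (chlorine source), Cl[Cu]Cl
Why: Chlorocyclocarbonylation of 2,3-allenols catalysed by divalent palladium; the O6-bound alkoxycarbonylpalladium adds to the central allene carbon C11, the resulting π-allylpalladium is cleaved by chloride at the terminal C13 and CuCl2 reoxidises the zerovalent metal, which closes the butenolide (5-exo acylpalladation) with C7=C11 in place and leaves C6 untouched.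

**Step 10**
Reactants: 20 chloromethyl butenolide
Product: 21 [(5R)-4-{[(tert-butyldimethylsilyl)oxy]methyl}-5-[(1E)-5-[(tert-butyldimethylsilyl)oxy]-6-{[(4-methoxybenzyl)oxy]methyl}-2-methylhepta-1,6-dien-1-yl]-2-oxo-2,5-dihydrofuran-3-yl]methyl acetate
Conditions: KOAc, AcOH (buffer), DMF, rt
Reagents that add atoms: potassium acetate, CC(=O)[O-].[K+]
Why: SN2 displacement at a doubly activated primary allylic chloride; the acetic acid buffer keeps the medium too weakly basic to remove H6, and SN2' attack is blocked by the fully substituted C7.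

**Step 11**
Reactants: 21 PMB ether
Product: 22 [(5R)-4-{[(tert-butyldimethylsilyl)oxy]methyl}-5-[(1E)-5-[(tert-butyldimethylsilyl)oxy]-6-(hydroxymethyl)-2-methylhepta-1,6-dien-1-yl]-2-oxo-2,5-dihydrofuran-3-yl]methyl acetate
Conditions: DDQ, CH2Cl2–pH 7 buffer, 0 °C
Reagents that add atoms: none
Why: Oxidative PMB cleavage by hydride abstraction at the electron-rich benzylic position; silyl ethers, acetate and the electron-poor butenolide are inert to DDQ.

**Step 12**
Reactants: 22 primary allylic alcohol
Product: 23 [(5R)-5-[(1E)-6-(bromomethyl)-5-[(tert-butyldimethylsilyl)oxy]-2-methylhepta-1,6-dien-1-yl]-4-{[(tert-butyldimethylsilyl)oxy]methyl}-2-oxo-2,5-dihydrofuran-3-yl]methyl acetate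
Conditions: CBr4, PPh3, CH2Cl2, 0 °C
Reagents that add atoms: carbon tetrabromide, BrC(Br)(Br)Br
Why: Appel reaction; neutral SN2 bromination of the primary allylic alcohol through its alkoxyphosphonium salt, compatible with silyl ethers, acetate and lactone.

**Step 13**
Reactants: 23 bis(silyl ether) bromide
Product: 24 [(5R)-5-[(1E)-6-(bromomethyl)-5-hydroxy-2-methylhepta-1,6-dien-1-yl]-4-(hydroxymethyl)-2-oxo-2,5-dihydrofuran-3-yl]methyl acetate
Conditions: HF (48 % aq), MeCN, 0 °C to rt
Reagents that add atoms: none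
Why: Acidic fluoride desilylation frees the C1 and C8 carbinols together, and the weakly nucleophilic, non-basic medium spares the allylic bromide, the acetate and H6.

**Step 14**
Reactants: 24 diol bromide
Product: 25 [(5R)-5-[(1E)-6-(bromomethyl)-2-methyl-5-oxohepta-1,6-dien-1-yl]-4-formyl-2-oxo-2,5-dihydrofuran-3-yl]methyl acetate
Conditions: DMP (3 equiv), CH2Cl2, 0 °C to rt; short silica plug, used at once
Reagents that add atoms: none
Why: Double Dess–Martin oxidation turns C8–OH into the aldehyde and both C1 epimers into one 2-(bromomethyl)enone under base-free conditions, so the acidic H6 of the formylbutenolide should not exchange.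

**Step 15**
Reactants: 25 butenolide aldehyde with the 2-(bromomethyl)enone
Product: 27 (6R,8S)-13-acetoxy-8-hydroxy-1-oxogermacra-4E,7(11),10(14)-trien-12,6-olide, via allylchromium dichloride 26 (not isolated)
Conditions: CrCl2 (10 equiv), THF, 23 °C, 25 added by syringe pump over 12 h (final 1 mM); then H2O
Reagents that add atoms: none
Why: Two equivalents of divalent chromium reduce the allylic C–Br bond by successive single-electron transfers to the 2-acylallylchromium 26, whose free methylene terminus adds to the chromium-bound C8 aldehyde through a closed six-membered transition state with allyl transposition, forming C8–C9 and leaving C14 as an exocyclic methylene conjugated with the C1 ketone. The closest known reaction type is the intramolecular Nozaki–Hiyama–Kishi (Barbier-type) allylation of aldehydes with 2-(bromomethyl)acrylate-type halides that closes ten-membered germacranolide carbocycles. The ten-membered ring closes in the 10-exo-trig mode at the aldehyde carbon, O8 staying outside the ring, and the E C4=C5 alkene and the flat butenolide remove rotors from the tether. C8 is controlled by C6: the tether leaves C6 on the butenolide face that carries C5, so C9 must reach C8 from that face, and in the s-cis C11=C7–C8=O rotamer, which turns the chromium-bearing oxygen outward beside the C13 acetate (a possible extra ligand), this gives 8S, although the preference is not assured. The step needs chemoselectivity for the aldehyde and for the bromide; allylchromium reagents prefer aldehydes over ketones, esters and lactones, the allylic bromide is reduced far faster than the allylic acetate, and slow addition into excess CrCl2 at high dilution suppresses dimers and limits exposure of the electron-poor formylbutenolide to the reductant.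

**Step 16**
Reactants: 27 macrocyclic trienolide
Product: 28 (4R,5R,6S,8S)-13-acetoxy-4,5-epoxy-8-hydroxy-1-oxogermacra-7(11),10(14)-dien-12,6-olide
Conditions: DMDO (1.1 equiv), acetone–CH2Cl2, −20 to 0 °C
Reagents that add atoms: dimethyldioxirane, CC1(C)OO1
Why: Neutral electrophilic epoxidation picks the only electron-rich alkene; A(1,3) strain between the C15 methyl and C6 holds H6 in the alkene plane, the ring interior (C7 side) shields one face and oxygen should arrive from the periphery, syn to O6, giving the trans 4R,5R epoxide as in related germacranolide 4,5-epoxidations.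

**Step 17**
Reactants: 28 epoxy enone
Product: 30 (4R,5R,6S,8S,10R)-13-acetoxy-4,5-epoxy-8,10-dihydroxy-1-oxogermacr-7(11)-en-12,6-olide, via C10 hydroperoxide 29 (not isolated)
Conditions: Mn(dpm)3 (dpm = 2,2,6,6-tetramethylheptane-3,5-dionate, 10 mol %), PhSiH3, O2 (1 atm), i-PrOH–CH2Cl2, 0 °C; then P(OEt)3
Reagents that add atoms: dioxygen, O=O
Why: Mukaiyama-type hydration of an enone by hydrogen-atom transfer; a manganese hydride delivers H to terminal C14, the tertiary α-keto radical at C10 should be trapped by O2 on the outer face of the ring conformer that keeps C14 and C15 on the same side (O10 cis to O8, 10R), P(OEt)3 reduces the hydroperoxide, and the tetrasubstituted butenolide alkene is too hindered to compete while no methacrylate is present yet.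

**Step 18**
Reactants: 30 8,10-diol
Product: 31 (4R,5R,6S,8S,10R)-13-acetoxy-4,5-epoxy-10-hydroxy-8-methacryloyloxy-1-oxogermacr-7(11)-en-12,6-olide
Conditions: methacrylic anhydride, DMAP (cat.), i-Pr2NEt, CH2Cl2, 0 °C
Reagents that add atoms: methacrylic anhydride, C=C(C)C(=O)OC(=O)C(C)=C
Why: DMAP-catalysed acylation distinguishes the secondary C8 hydroxyl from the hindered tertiary C10 hydroxyl on steric grounds and proceeds with retention at C8.

**Step 19**
Reactants: 31 10-hydroxy methacrylate
Product: 32 glaucolide A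
Conditions: Ac2O (excess), DMAP, CH2Cl2, rt
Reagents that add atoms: acetic anhydride, CC(=O)OC(C)=O
Why: Nucleophilic catalysis by DMAP (Steglich-type acylation) with excess anhydride is the standard way to esterify tertiary alcohols and avoids the strong or Lewis acids that would open the epoxide.

**Compound list**

1 | geranyl acetate | CC(C)=CCC/C(C)=C/COC(C)=O | starting material
2 | secondary ozonide of the terminal alkene of 1 (3,3-dimethyl-1,2,4-trioxolane carrying the chain at C5) | CC1(C)OOC(CC/C(C)=C/COC(C)=O)O1 | intermediate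
3 | (2E)-3-methyl-6-oxohex-2-en-1-yl acetate | O=CCC/C(C)=C/COC(C)=O | intermediate
4 | 2,3-dibromopropene | C=C(Br)CBr | starting material
5 | 4-methoxybenzyl alcohol | COc1ccc(CO)cc1 | starting material
6 | sodium 4-methoxybenzyl oxide | [Na+].[O-]Cc1ccc(OC)cc1 | intermediate
7 | 1-{[(2-bromoprop-2-en-1-yl)oxy]methyl}-4-methoxybenzene | C=C(Br)COCc1ccc(OC)cc1 | intermediate
8 | 3-[(4-methoxybenzyl)oxy]prop-1-en-2-yllithium | [Li]C(=C)COCc1ccc(OC)cc1 | intermediate
9 | (2E)-6-hydroxy-7-{[(4-methoxybenzyl)oxy]methyl}-3-methylocta-2,7-dien-1-yl acetate (racemic at the carbinol) | C=C(COCc1ccc(OC)cc1)C(O)CC/C(C)=C/COC(C)=O | intermediate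
10 | 6-O-TBS ether of 9 | C=C(COCc1ccc(OC)cc1)C(CC/C(C)=C/COC(C)=O)O[Si](C)(C)C(C)(C)C | intermediate
11 | (2E)-6-(TBS-oxy)-7-(PMB-oxymethyl)-3-methylocta-2,7-dien-1-ol | C=C(COCc1ccc(OC)cc1)C(CC/C(C)=C/CO)O[Si](C)(C)C(C)(C)C | intermediate
12 | (2E)-6-(TBS-oxy)-7-(PMB-oxymethyl)-3-methylocta-2,7-dienal | C=C(COCc1ccc(OC)cc1)C(CC/C(C)=C/C=O)O[Si](C)(C)C(C)(C)C | intermediate
13 | tert-butyldimethyl(prop-2-yn-1-yloxy)silane | C#CCO[Si](C)(C)C(C)(C)C | starting material
14 | 2-(iodomethyl)-4,4,5,5-tetramethyl-1,3,2-dioxaborolane | ICB1OC(C)(C)C(C)(C)O1 | starting material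
15 | lithium acetylide of 13 | [Li]C#CCO[Si](C)(C)C(C)(C)C | intermediate
16 | lithium alkynyl(iodomethyl)pinacolboronate complex | [Li+].IC[B-]1(C#CCO[Si](C)(C)C(C)(C)C)OC(C)(C)C(C)(C)O1 | intermediate
17 | 4-(TBS-oxy)but-2-yn-1-ylboronic acid pinacol ester | CC(C)(C)[Si](C)(C)OCC#CCB1OC(C)(C)C(C)(C)O1 | intermediate
18 | O6-pinacolboryl ether of 19 | C=C=C(CO[Si](C)(C)C(C)(C)C)[C@H](OB1OC(C)(C)C(C)(C)O1)/C=C(\C)CCC(O[Si](C)(C)C(C)(C)C)C(=C)COCc1ccc(OC)cc1 | intermediate
19 | (4R,5E)-9-(TBS-oxy)-3-(TBS-oxymethyl)-10-(PMB-oxymethyl)-6-methylundeca-1,2,5,10-tetraen-4-ol | C=C=C(CO[Si](C)(C)C(C)(C)C)[C@H](O)/C=C(\C)CCC(O[Si](C)(C)C(C)(C)C)C(=C)COCc1ccc(OC)cc1 | intermediate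
20 | (5R)-3-(chloromethyl)-4-(TBS-oxymethyl)-5-[(1E)-5-(TBS-oxy)-6-(PMB-oxymethyl)-2-methylhepta-1,6-dien-1-yl]furan-2(5H)-one | CC(C)(C)[Si](C)(C)OCC1=C(CCl)C(=O)O[C@@H]1/C=C(\C)CCC(O[Si](C)(C)C(C)(C)C)C(=C)COCc1ccc(OC)cc1 | intermediate
21 | 3-(acetoxymethyl) analogue of 20 | CC(C)(C)[Si](C)(C)OCC1=C(COC(C)=O)C(=O)O[C@@H]1/C=C(\C)CCC(O[Si](C)(C)C(C)(C)C)C(=C)COCc1ccc(OC)cc1 | intermediate
22 | primary allylic alcohol from 21 (side chain C(=CH2)CH2OH) | CC(C)(C)[Si](C)(C)OCC1=C(COC(C)=O)C(=O)O[C@@H]1/C=C(\C)CCC(O[Si](C)(C)C(C)(C)C)C(=C)CO | intermediate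
23 | allylic bromide from 22 (side chain C(=CH2)CH2Br) | CC(C)(C)[Si](C)(C)OCC1=C(COC(C)=O)C(=O)O[C@@H]1/C=C(\C)CCC(O[Si](C)(C)C(C)(C)C)C(=C)CBr | intermediate
24 | C1,C8-diol bromide | OCC1=C(COC(C)=O)C(=O)O[C@@H]1/C=C(\C)CCC(O)C(=C)CBr | intermediate
25 | [(5R)-5-[(1E)-6-(bromomethyl)-2-methyl-5-oxohepta-1,6-dien-1-yl]-4-formyl-2-oxo-2,5-dihydrofuran-3-yl]methyl acetate | O=CC1=C(COC(C)=O)C(=O)O[C@@H]1/C=C(\C)CCC(=O)C(=C)CBr | intermediate
26 | 2-acylallylchromium dichloride derived from 25 | O=CC1=C(COC(C)=O)C(=O)O[C@@H]1/C=C(\C)CCC(=O)C(=C)C[Cr](Cl)Cl | intermediate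
27 | (6R,8S)-13-acetoxy-8-hydroxy-1-oxogermacra-4E,7(11),10(14)-trien-12,6-olide | O[C@H]1CC(=C)C(=O)CC/C(C)=C/[C@H]2OC(=O)C(COC(C)=O)=C12 | intermediate
28 | (4R,5R,6S,8S)-13-acetoxy-4,5-epoxy-8-hydroxy-1-oxogermacra-7(11),10(14)-dien-12,6-olide | O[C@H]1CC(=C)C(=O)CC[C@@]2(C)O[C@@H]2[C@H]2OC(=O)C(COC(C)=O)=C12 | intermediate
29 | (10R)-10-hydroperoxide corresponding to 30 | O[C@H]1C[C@@](C)(OO)C(=O)CC[C@@]2(C)O[C@@H]2[C@H]2OC(=O)C(COC(C)=O)=C12 | intermediate
30 | (4R,5R,6S,8S,10R)-13-acetoxy-4,5-epoxy-8,10-dihydroxy-1-oxogermacr-7(11)-en-12,6-olide | O[C@H]1C[C@@](C)(O)C(=O)CC[C@@]2(C)O[C@@H]2[C@H]2OC(=O)C(COC(C)=O)=C12 | intermediate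
31 | 8-O-methacrylate of 30 | C=C(C)C(=O)O[C@H]1C[C@@](C)(O)C(=O)CC[C@@]2(C)O[C@@H]2[C@H]2OC(=O)C(COC(C)=O)=C12 | intermediate
32 | glaucolide A (4R,5R,6S,8S,10R) | C=C(C)C(=O)O[C@H]1C[C@@](C)(OC(C)=O)C(=O)CC[C@@]2(C)O[C@@H]2[C@H]2OC(=O)C(COC(C)=O)=C12 | target

**Totals**

Total step count: 19.
Longest linear sequence: 17 steps (steps 1, 3–6 and 8–19, from geranyl acetate).

**Three steps most likely to fail**

1. Step 15, poor facial selectivity at C8. If the chromium-bound aldehyde reacts through its s-trans rotamer, C9 adds to the other face of C8=O and the 8R carbinol prevails. The fallback replaces retentive acylation by an inverting esterification.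
   - It sets out from 25: the same ring closure is accepted as it comes and gives the 8-epi macrocycle F1.
   - DMDO epoxidation gives the 8-epi epoxide F2.
   - The Mn(dpm)3/PhSiH3/O2 hydration runs through the 8-epi hydroperoxide F3 to the 8-epi diol F4.
   - Mitsunobu esterification of F4 with methacrylic acid (PPh3, DIAD, toluene, 0 °C) displaces the activated secondary C8 oxygen with inversion, leaves the tertiary C10 hydroxyl alone, and comes back to the route at 31.

2. Step 17, poor facial selectivity in the capture of the planar C10 radical by O2, or plain conjugate reduction when that capture is slow. The fallback is a two-electron sequence in which a reagent chooses the face.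
   - It sets out from 28: silylation (Et3SiCl, imidazole, CH2Cl2) gives the 8-O-triethylsilyl ether F5.
   - 1,4-Hydrosilylation (Et3SiH, RhCl(PPh3)3 cat., THF, 40 °C) gives the ring enol silane F6.
   - Rubottom-type oxidation under Shi epoxidation conditions gives the 8,10-bis(triethylsilyl) ether F7. The chiral dioxirane comes from the D-fructose-derived ketone, or its enantiomer, and KHSO5, buffered at pH 8.
   - HF·pyridine removes both silyl groups and comes back to the route at 30.

3. Step 19, sluggish acylation of the hindered tertiary α-ketol hydroxyl. During a long reaction the amine can open the epoxide through deprotonation at C6 or trigger an α-ketol shift. The fallback delivers the acetyl group through a tether and reverses the order of the two esterifications.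
   - It sets out from 30: trimethyl orthoacetate with PPTS (cat.) in CH2Cl2 ties the cis O8/O10 pair into the cyclic orthoacetate F8.
   - Kinetic hydrolysis (aqueous AcOH, 0 °C), which leaves the acyl group on the more hindered oxygen of cyclic orthoesters, gives the 10-acetate 8-alcohol F9.
   - Methacrylic anhydride with DMAP at the free secondary O8 comes back to the route at 32.

**Further compounds**

F1 | step 15 | (6R,8R)-13-acetoxy-8-hydroxy-1-oxogermacra-4E,7(11),10(14)-trien-12,6-olide (8-epi macrocycle) | O[C@@H]1CC(=C)C(=O)CC/C(C)=C/[C@H]2OC(=O)C(COC(C)=O)=C12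
F2 | step 15 | (4R,5R,6S,8R)-13-acetoxy-4,5-epoxy-8-hydroxy-1-oxogermacra-7(11),10(14)-dien-12,6-olide (8-epi epoxide) | O[C@@H]1CC(=C)C(=O)CC[C@@]2(C)O[C@@H]2[C@H]2OC(=O)C(COC(C)=O)=C12
F3 | step 15 | (8R,10R)-10-hydroperoxide (8-epi hydroperoxide) | O[C@@H]1C[C@@](C)(OO)C(=O)CC[C@@]2(C)O[C@@H]2[C@H]2OC(=O)C(COC(C)=O)=C12
F4 | step 15 | (4R,5R,6S,8R,10R)-13-acetoxy-4,5-epoxy-8,10-dihydroxy-1-oxogermacr-7(11)-en-12,6-olide (8-epi diol) | O[C@@H]1C[C@@](C)(O)C(=O)CC[C@@]2(C)O[C@@H]2[C@H]2OC(=O)C(COC(C)=O)=C12
F5 | step 17 | 8-O-triethylsilyl ether of 28 | CC[Si](CC)(CC)O[C@H]1CC(=C)C(=O)CC[C@@]2(C)O[C@@H]2[C@H]2OC(=O)C(COC(C)=O)=C12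
F6 | step 17 | ring enol silane, C1(OSiEt3)=C10(CH3) with the ring bonds cis, 8-O-triethylsilyl | CC[Si](CC)(CC)O[C@H]1C/C(C)=C(/O[Si](CC)(CC)CC)CC[C@@]2(C)O[C@@H]2[C@H]2OC(=O)C(COC(C)=O)=C12
F7 | step 17 | 8,10-bis(triethylsilyl) ether of 30 | CC[Si](CC)(CC)O[C@H]1C[C@@](C)(O[Si](CC)(CC)CC)C(=O)CC[C@@]2(C)O[C@@H]2[C@H]2OC(=O)C(COC(C)=O)=C12
F8 | step 19 | cyclic O8,O10-orthoacetate of 30 (2-methoxy-2-methyl-1,3-dioxane, orthoester carbon undefined) | COC1(C)O[C@H]2C[C@@](C)(O1)C(=O)CC[C@@]3(C)O[C@@H]3[C@H]3OC(=O)C(COC(C)=O)=C23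
F9 | step 19 | (4R,5R,6S,8S,10R)-10,13-diacetoxy-4,5-epoxy-8-hydroxy-1-oxogermacr-7(11)-en-12,6-olide (10-acetate 8-alcohol) | O[C@H]1C[C@@](C)(OC(C)=O)C(=O)CC[C@@]2(C)O[C@@H]2[C@H]2OC(=O)C(COC(C)=O)=C12
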